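**Retrosynthetic overview**

1. The target is the meso (2R,3S) lignan. Ring B is detached at its benzylic CH2–aryl bond, giving a primary alkyllithium that already carries ring A and both stereocentres, and a 3-alkoxybenzyne generated from a 5-chloro-1,2,3-trialkoxybenzene.
2. Enabling feature: in ring B the carbon that bears the chain (C1) and the unsubstituted C2–H lie directly beside the C3 methoxy oxygen (mirrored by C6–H and C5–OMe). This OMe acidifies the C–H next to chlorine for aryne formation and polarises the C1≡C2 aryne so that carbon adds at C1 and the anion, later H, sits at C2.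
3. The alkyl fragment comes from commercial meso-2,3-dimethylsuccinic acid, which supplies both stereocentres: meso diol, then cyclic sulfate, then a single opening by the ring-A aryl Grignard, then alcohol and iodide.
4. Both aromatic rings come preformed from one bromide, the isopropyl ether of 4-bromo-2,6-dimethoxyphenol, used once as a Grignard reagent (ring A) and once, after Br to Cl exchange, as the aryne precursor (ring B).
5. No ring of the target is constructed. The only ring formed is the temporary dioxathiepane (step 2), opened in step 4. A final BCl3 step removes both isopropyl groups.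

Key step: step 7

Assumption: the descriptors of the target SMILES correspond to the achiral meso (2R,3S) diastereomer, so only relative configuration has to be controlled. Desymmetrised intermediates are racemic and are drawn as one enantiomer; both enantiomers converge on the meso product.

**Route**

Step 1
Reactants: 1 meso-2,3-dimethylsuccinic acid
Product: 2 meso-2,3-dimethylbutane-1,4-diol
Conditions: LiAlH4, THF, 0 °C to reflux; then H2O, aq NaOH
Reagents that add atoms: none
Why: Hydride reduction of both carboxyl groups to primary alcohols should proceed without enolisation of the carboxylate salts, so the meso (2R,3S) relation of the commercial acid, the source of both stereocentres of the target, is carried over unchanged.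

Step 2
Reactants: 2 meso-2,3-dimethylbutane-1,4-diol
Product: 4 cis-5,6-dimethyl-1,3,2-dioxathiepane 2,2-dioxide, via cyclic sulfite 3 (not isolated)
Conditions: SOCl2, CH2Cl2, reflux; then RuCl3 hydrate (cat.), NaIO4, MeCN/CH2Cl2/H2O, 0 °C to rt
Reagents that add atoms: thionyl chloride O=S(Cl)Cl; sodium periodate [Na+].[O-]I(=O)(=O)=O
Why: Cyclic sulfite formation followed by ruthenium-catalysed periodate oxidation is the standard two-stage cyclic sulfate synthesis, established for 1,4-diols, and turns the meso diol into a temporary seven-membered electrophile that can be opened only once.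

Step 3
Reactants: 5 4-bromo-2,6-dimethoxyphenol
Product: 6 5-bromo-2-isopropoxy-1,3-dimethoxybenzene
Conditions: 2-bromopropane, K2CO3, DMF, 70 °C
Reagents that add atoms: 2-bromopropane CC(C)Br
Why: Williamson etherification of the acidic phenol should install an isopropyl ether, chosen because it survives Grignard and organolithium reagents and is cleaved by BCl3 in the presence of methyl ethers.

Step 4
Reactants: 4 cis-5,6-dimethyl-1,3,2-dioxathiepane 2,2-dioxide; 6 5-bromo-2-isopropoxy-1,3-dimethoxybenzene
Product: 9 rac-(2R,3R)-4-(4-isopropoxy-3,5-dimethoxyphenyl)-2,3-dimethylbutan-1-ol, via arylmagnesium bromide 7 (not isolated), via sulfate monoester salt 8 (not isolated)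
Conditions: 6, Mg, THF, rt to 45 °C; then 4, CuI (10 mol %), THF, −30 to 0 °C; then 20% aq H2SO4, Et2O, rt
Reagents that add atoms: none
Why: Copper-catalysed SN2 opening of the cyclic sulfate by the aryl Grignard at a primary carbon should stop after one alkylation because the sulfate monoester anion is inert, so the meso ring is desymmetrised cleanly (attack at either enantiotopic CH2 gives the racemate with the erythro relation intact), and acid hydrolysis with S–O cleavage leaves both stereocentres untouched.

Step 5
Reactants: 9 rac-(2R,3R)-4-(4-isopropoxy-3,5-dimethoxyphenyl)-2,3-dimethylbutan-1-ol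
Product: 10 rac-5-[(2R,3R)-4-iodo-2,3-dimethylbutyl]-2-isopropoxy-1,3-dimethoxybenzene
Conditions: I2, PPh3, imidazole, CH2Cl2, 0 °C to rt
Reagents that add atoms: iodine II
Why: The Appel reaction should convert the primary alcohol into the iodide by SN2 at CH2, remote from both stereocentres.

Step 6
Reactants: 6 5-bromo-2-isopropoxy-1,3-dimethoxybenzene
Product: 12 5-chloro-2-isopropoxy-1,3-dimethoxybenzene, via aryllithium 11 (not isolated)
Conditions: n-BuLi, THF, −78 °C; then C2Cl6, −78 °C to rt
Reagents that add atoms: hexachloroethane ClC(Cl)(Cl)C(Cl)(Cl)Cl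
Why: Bromine–lithium exchange followed by electrophilic chlorination with hexachloroethane should replace the exchange-prone bromide by a chloride, which alkyllithiums deprotonate at the ortho position instead of exchanging.

Step 7
Reactants: 10 rac-5-[(2R,3R)-4-iodo-2,3-dimethylbutyl]-2-isopropoxy-1,3-dimethoxybenzene; 12 5-chloro-2-isopropoxy-1,3-dimethoxybenzene
Product: 17 meso-(2R,3S)-1,4-bis(4-isopropoxy-3,5-dimethoxyphenyl)-2,3-dimethylbutane, via alkyllithium 13 (not isolated), via lithiated chloroarene 14 (not isolated), via aryne 15 (not isolated), via aryllithium adduct 16 (not isolated)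
Conditions: (a) 10, t-BuLi (2.1 equiv), Et2O/pentane, −78 °C; (b) 12 (1.5 equiv), n-BuLi (1.45 equiv), THF, −78 °C; (c) solution (a) added to (b), −78 to 0 °C; then MeOH
Reagents that add atoms: none
Why: Ortho-lithiation of 12 at the C–H flanked by Cl and OMe gives 14, which loses LiCl on warming to the 3-alkoxybenzyne 15; the primary alkyllithium 13 then adds to the aryne and the aryllithium 16 is protonated on quench, so that in one operation the two aryne carbons take up the alkyl chain and a hydrogen (net ipso replacement of Cl). The closest known reaction type is the aryne-mediated alkylation of 3,5-dialkoxy-halobenzenes and 3-haloanisoles by alkyllithiums. The regioselectivity that is needed is attack at the aryne carbon remote from the methoxy group: the σ-withdrawing OMe on the neighbouring ring carbon distorts the triple bond (more electrophilic distal carbon) and stabilises the carbanion that develops beside oxygen, and the two possible deprotonation sites of 12 are equivalent by symmetry. The chemoselectivity that is needed is capture of 15 by 13 and not by the aryllithiums 14 and 16, which should be secured by their 2,6-disubstitution and by the higher nucleophilicity of a primary alkyllithium, while pre-lithiation of 12 with sacrificial n-BuLi keeps 13 from being spent as base. No ring is closed and no stereocentre is formed; the two methyl-bearing carbons are not acidic and pass unchanged, and attachment of the second identical aryl group turns the racemic erythro fragment into the meso compound 17.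

Step 8
Reactants: 17 meso-(2R,3S)-1,4-bis(4-isopropoxy-3,5-dimethoxyphenyl)-2,3-dimethylbutane
Product: 18 4,4'-[(2R,3S)-2,3-dimethylbutane-1,4-diyl]bis(2,6-dimethoxyphenol)
Conditions: BCl3 (1 M in CH2Cl2), CH2Cl2, −78 to 0 °C; then H2O
Reagents that add atoms: none
Why: Lewis-acid dealkylation with BCl3 should cleave the two secondary isopropyl aryl ethers at low temperature, at the most basic, out-of-plane central oxygen, while the four methyl ethers and the stereocentres remain untouched.

**Compound list**

1 | meso-2,3-dimethylsuccinic acid, (2R,3S) | OC(=O)[C@@H](C)[C@@H](C)C(=O)O | starting material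
2 | meso-2,3-dimethylbutane-1,4-diol, (2R,3S) | OC[C@@H](C)[C@@H](C)CO | intermediate
3 | cis-5,6-dimethyl-1,3,2-dioxathiepane 2-oxide (cyclic sulfite, mixture at sulfur) | O=S1OC[C@@H](C)[C@@H](C)CO1 | intermediate
4 | cis-5,6-dimethyl-1,3,2-dioxathiepane 2,2-dioxide (meso cyclic sulfate) | O=S1(=O)OC[C@@H](C)[C@@H](C)CO1 | intermediate
5 | 4-bromo-2,6-dimethoxyphenol | COc1cc(Br)cc(OC)c1O | starting material
6 | 5-bromo-2-isopropoxy-1,3-dimethoxybenzene | COc1cc(Br)cc(OC)c1OC(C)C | intermediate
7 | (4-isopropoxy-3,5-dimethoxyphenyl)magnesium bromide | COc1cc([Mg]Br)cc(OC)c1OC(C)C | intermediate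
8 | bromomagnesium 4-(4-isopropoxy-3,5-dimethoxyphenyl)-2,3-dimethylbutyl sulfate (racemic, erythro) | COc1cc(C[C@@H](C)[C@@H](C)COS(=O)(=O)O[Mg]Br)cc(OC)c1OC(C)C | intermediate
9 | rac-(2R,3R)-4-(4-isopropoxy-3,5-dimethoxyphenyl)-2,3-dimethylbutan-1-ol (erythro, meso-type relation) | COc1cc(C[C@@H](C)[C@@H](C)CO)cc(OC)c1OC(C)C | intermediate
10 | rac-5-[(2R,3R)-4-iodo-2,3-dimethylbutyl]-2-isopropoxy-1,3-dimethoxybenzene (erythro) | COc1cc(C[C@@H](C)[C@@H](C)CI)cc(OC)c1OC(C)C | intermediate
11 | (4-isopropoxy-3,5-dimethoxyphenyl)lithium | COc1cc([Li])cc(OC)c1OC(C)C | intermediate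
12 | 5-chloro-2-isopropoxy-1,3-dimethoxybenzene | COc1cc(Cl)cc(OC)c1OC(C)C | intermediate
13 | [4-(4-isopropoxy-3,5-dimethoxyphenyl)-2,3-dimethylbutyl]lithium (racemic, same relative configuration as 10) | COc1cc(C[C@@H](C)[C@@H](C)C[Li])cc(OC)c1OC(C)C | intermediate
14 | (6-chloro-3-isopropoxy-2,4-dimethoxyphenyl)lithium | COc1cc(Cl)c([Li])c(OC)c1OC(C)C | intermediate
15 | 4-isopropoxy-3,5-dimethoxybenzyne (1,2-didehydro-4-isopropoxy-3,5-dimethoxybenzene) | COC1=C(OC(C)C)C(OC)=CC#C1 | intermediate
16 | {6-[4-(4-isopropoxy-3,5-dimethoxyphenyl)-2,3-dimethylbutyl]-3-isopropoxy-2,4-dimethoxyphenyl}lithium (racemic, erythro) | COc1cc(C[C@@H](C)[C@@H](C)Cc2cc(OC)c(OC(C)C)c(OC)c2[Li])cc(OC)c1OC(C)C | intermediate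
17 | meso-(2R,3S)-1,4-bis(4-isopropoxy-3,5-dimethoxyphenyl)-2,3-dimethylbutane | COc1cc(C[C@@H](C)[C@@H](C)Cc2cc(OC)c(OC(C)C)c(OC)c2)cc(OC)c1OC(C)C | intermediate
18 | 4,4'-[(2R,3S)-2,3-dimethylbutane-1,4-diyl]bis(2,6-dimethoxyphenol) (meso) | COc1cc(C[C@@H](C)[C@@H](C)Cc2cc(OC)c(O)c(OC)c2)cc(OC)c1O | target

**Step count**

Total steps: 8. Longest linear sequence: 6 steps (steps 1, 2, 4, 5, 7, 8).

**Steps most likely to fail**

1. Step 7. The aryne may be consumed by the aryllithiums 14 and 16 (oligoaryl formation), or the alkyllithium 13 may be lost by proton transfer before the aryne is released, which would return the reduced alkane. Fallback: setting out from iodide 10, zinc insertion (Zn dust, LiCl, THF) should give the alkylzinc iodide F1. A palladium-catalysed Negishi coupling of this reagent with bromide 6 (Pd(OAc)2, dialkylbiarylphosphine ligand, THF/NMP) should give 17, where the route is rejoined.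

2. Step 4. Substitution at the β-branched CH2 of the cyclic sulfate may be slow, allowing homocoupling of the Grignard reagent or attack at sulfur. Fallback: setting out from diol 2, monosilylation (NaH, TBSCl, THF) should give the racemic mono-TBS ether F2. An Appel reaction should convert it into the silyloxy iodide F3. Copper-catalysed coupling with Grignard reagent 7 should give the aryl silyl ether F4, and TBAF should release alcohol 9, where the route is rejoined.

3. Step 2. Closure of the seven-membered sulfite may lose out to cyclodehydration to the tetrahydrofuran or to chain oligomerisation. Fallback: setting out from diol 2, a double Appel reaction should give meso-1,4-diiodo-2,3-dimethylbutane F5. Used in threefold excess with Grignard reagent 7 and catalytic Li2CuCl4, so that mono-arylation dominates and the surplus is recovered, it should give iodide 10 directly, where the route is rejoined.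

**Further compounds**

F1 | step 7 | [4-(4-isopropoxy-3,5-dimethoxyphenyl)-2,3-dimethylbutyl]zinc iodide (racemic, erythro) | COc1cc(C[C@@H](C)[C@@H](C)C[Zn]I)cc(OC)c1OC(C)C
F2 | step 4 | 4-(tert-butyldimethylsilyloxy)-2,3-dimethylbutan-1-ol (racemic, erythro) | CC(C)(C)[Si](C)(C)OC[C@@H](C)[C@@H](C)CO
F3 | step 4 | tert-butyl(4-iodo-2,3-dimethylbutoxy)dimethylsilane (racemic, erythro) | CC(C)(C)[Si](C)(C)OC[C@@H](C)[C@@H](C)CI
F4 | step 4 | tert-butyl[4-(4-isopropoxy-3,5-dimethoxyphenyl)-2,3-dimethylbutoxy]dimethylsilane (racemic, erythro) | COc1cc(C[C@@H](C)[C@@H](C)CO[Si](C)(C)C(C)(C)C)cc(OC)c1OC(C)C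
F5 | step 2 | meso-1,4-diiodo-2,3-dimethylbutane | IC[C@@H](C)[C@@H](C)CI
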